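The readings come from a simulation on assumed constants; noise was put on by code.

One ratio should hold still while the substrate disappears, and that is what we watch: left-handed product over right-handed product.

| setting | midnight | autumn | flask |
|---|---|---|---|
| left-handed substrate | 0.050 M | 0.050 M | 0.050 M |
| right-handed substrate | 0.050 M | 0.050 M | 0.050 M |
| solid reagent | 3 equiv | 3 equiv | 3.00 equiv |
| racemization catalyst | 2 mol% | 8 mol% | 4 mol% |
| remark | run made earlier | run made earlier |  |
| time |  |  | 2.5 h |

| run | time / h | left-handed product / % | right-handed product / % |
|---|---|---|---|
| midnight | 0.200 | 0.7 | 0 |
| midnight | 0.417 | 4.6 | 1.8 |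
| midnight | 0.667 | 9.0 | 4.3 |
| midnight | 1.33 | 18.9 | 9.0 |
| midnight | 2.50 | 34.9 | 14.2 |
| autumn | 0.200 | 1.3 | 0.5 |
| autumn | 0.667 | 8.5 | 3.9 |
| autumn | 1.33 | 17.8 | 9.2 |
| autumn | 2.00 | 29.1 | 12.7 |
| autumn | 2.50 | 33.9 | 15.3 |

(scatter of a reading: 0.5 percentage points)

- partner is single-handed; left-handed substrate and right-handed substrate are mirror images of each other, charged as a racemate, each of them at the stated concentration
- as a solid, counted per litre of solution: solid reagent
- at the start none of the solid reagent is in solution
- an excess is below zero if the other one leads
- the handed part of partner does not stay in what it makes, so the products of the two hands are mirror images too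

- left-handed product and right-handed product together, in percent of the left-handed substrate and right-handed substrate charged together, at 2.5 h
- excess of left-handed product over right-handed product in the product at 2.5 h
- whether the exchange between left-handed substrate and right-handed substrate keeps pace with the reaction: how far the product's excess at 2.5 h gets from its value without exchange to its value with instant exchange (above 80 % keeps pace, below 20 % hardly takes part, else lags behind)

Midnight and autumn look nearly the same. Midnight carries 2 mol% of racemization catalyst and autumn 8 mol%. We count the fraction left, not the fraction made. At 2.50 h midnight has 50.9 % of the two substrates left and autumn 50.8 %. They differ by 0.1 percentage points, and a reading scatters by 0.5 points. So we pool them: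

s = left-handed product / right-handed product = 2.33

This reading is the selectivity factor, the left-handed product made per right-handed product. Pooled at 1.33 h, the same ratio reads 2.02, so it stands higher later than earlier, and it does not fall as the fraction left shrinks. We read this as exchange that holds the two substrates level in both runs. Our flask, at 4 mol% of racemization catalyst, lies between the two runs. Our own reckoning for the flask is:

excess = (s − 1)/(s + 1) = 40.0 %

yield = mean of the two runs = 49.1 %

The forecast gives 49 %, an excess of 39 %, and says the exchange keeps pace. Its ground is that no exchange “would let the excess fall to about 26% at 49% yield”. Our excess is 40.0 %, the forecast's 39 %.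

    partner + left-handed substrate → left-handed product (k = 0.00910 L mol⁻¹ s⁻¹)
    partner + right-handed substrate → right-handed product (k = 0.00390 L mol⁻¹ s⁻¹)
    left-handed substrate + racemization catalyst ⇌ right-handed substrate + racemization catalyst, rate k3*[racemization catalyst]*[left-handed substrate] forward; the back reaction follows from the equilibrium constant (k = 34.0 L mol⁻¹ s⁻¹)
    solid reagent ⇌ partner, rate k4*(cs4 - [partner]) while solid is left; crystals form when [partner] > cs4 (solubility = 23.0 mM, k = 6.50 × 10⁻⁴ s⁻¹)
    racemization catalyst ⇌ dormant form (K = 1.20, k = 0.0180 s⁻¹)

The flask gives 50.1 % with an excess of 40.0 %, and the exchange keeps pace, 99.6 % of the way. At 2.50 h the excess of right-handed substrate among what is left is 0.0625 %. Splitting the yield by s gives 35.1 % of left-handed product, and the flask holds 35.1 %. The neighbour charged with 0.750 equiv of solid reagent reaches 35.8 %, with 0 % of its solid reagent left. There s gives 25.0 %, and that neighbour holds 25.1 % of left-handed product at 2.50 h.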